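**Assumption:** the target, 1-(4-hydroxy-3-methoxyphenyl)hexadecane-3,5-dione (C23H36O4), has no stereocentres or stereogenic double bonds, so the "single enantiomer" requirement is moot; it is an achiral keto/enol tautomer mixture.

**Retrosynthetic overview**
1. Disconnect the C4–C5 bond of the 1,3-diketone (crossed Claisen): a methyl-ketone enolate plus a C12 acyl donor.
2. The enolate component is zingerone, which already carries the aryl ring, the OH/OMe pattern and the CH2CH2C(=O)CH3 chain. The acyl donor is methyl dodecanoate.
3. No rings are formed (the only ring, the guaiacyl arene, is purchased) and no protecting groups are used. The phenol is carried as its lithium phenoxide.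

**Step 1**
Reactants: 1, zingerone [4-(4-hydroxy-3-methoxyphenyl)butan-2-one], 2.2 equiv; 2, methyl dodecanoate (methyl laurate), 1.0 equiv, limiting.
Product: 3, [12]-gingerdione [1-(4-hydroxy-3-methoxyphenyl)hexadecane-3,5-dione], achiral, expected mainly as the enol tautomer.
Conditions: LDA (4.5 equiv, i.e. about 2.05 per 1), THF, −78 °C, 1 h; then 2, −78 °C → rt, 12 h; 1 M HCl to pH 3–4; SiO2 chromatography (excess 1 recovered).
Reagents that add atoms: none beyond reactant 2, methyl dodecanoate, CCCCCCCCCCCC(=O)OC, which supplies the dodecanoyl unit (C12H23O) and loses MeOH.
Why: this is a crossed Claisen condensation (C-acylation of a ketone enolate) in which LDA removes the phenol proton and then the kinetically favoured CH3 proton to give the phenoxide/terminal-enolate dianion, which attacks the ester and expels methoxide to give the diketone as its stable β-diketonate (the second equivalent of dianion absorbs the acidic product proton), while the phenoxide cannot be permanently acylated by a methyl ester; no stereocentre is created.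

Atom check: C11H14O3 (1) + C13H26O2 (2) → C23H36O4 (3) + CH4O. The new bond joins the former CH3 carbon of 1 to the ester carbonyl carbon of 2, giving C11H23–C(=O)–CH2–C(=O)–CH2CH2–Ar, which matches the target SMILES. The aryl OMe and the alkyl chain are inert to LDA, and the mild acid work-up regenerates the free phenol and the neutral diketone.

**Compound list**
1 | Zingerone, 4-(4-hydroxy-3-methoxyphenyl)butan-2-one | CC(=O)CCc1ccc(O)c(OC)c1 | starting material
2 | Methyl dodecanoate (methyl laurate) | CCCCCCCCCCCC(=O)OC | starting material
3 | [12]-Gingerdione, 1-(4-hydroxy-3-methoxyphenyl)hexadecane-3,5-dione | CCCCCCCCCCCC(=O)CC(=O)CCc1ccc(O)c(OC)c1 | target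

**Total step count:** 1
**Longest linear sequence:** 1 step

**Most likely failures**
The route has only one step, so these are its three most likely failure modes, each with a fallback that changes the approach.

1. **The dilithio phenoxide/enolate is poorly soluble or sluggish toward the unactivated ester, giving low conversion.**
   Fallback: a protected three-step route.
   - Protect zingerone as its TBS ether (TBSCl, imidazole, DMF).
   - Form the enolate with LDA at −78 °C and acylate with the more reactive N-dodecanoylbenzotriazole (from lauroyl chloride and benzotriazole).
   - Remove the silyl group with TBAF/AcOH.

2. **Regiochemical leakage (acylation at C3 after enolate equilibration) or zingerone self-aldol on warming.**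
   Fallback: a boron-template (Pabon-type) route in which chelation fixes the regiochemistry.
   - Condense vanillin with pentadecane-2,4-dione (from 2-tridecanone and EtOAc with NaH) using B2O3, B(OBu)3 and n-BuNH2 in EtOAc; the boron chelate masks the central CH2 and directs condensation to the terminal CH3, giving (E)-[12]-dehydrogingerdione.
   - Hydrogenate the C=C chemoselectively (H2, Pd/C, EtOAc).

3. **Product loss through competing ester self-condensation or over-acylation, or difficult separation from the excess zingerone.**
   Fallback: reverse the polarity so the diketone is made first and the aryl unit is attached last.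
   - Generate the Hauser dianion of pentadecane-2,4-dione (NaH, then n-BuLi, THF, 0 °C).
   - Alkylate at the terminal CH3 with 4-(benzyloxy)-3-methoxybenzyl chloride.
   - Remove the benzyl group by hydrogenolysis (H2, Pd/C).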